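**Retrosynthetic overview**
- Feature: each ring carries its n-propyl group ortho to the carbonyl-bearing carbon (C6 in ring A, C6' in ring B). Read as oxygen, these positions turn both rings into 2,4,6-trioxygenated benzoyl units. In the 4-O-methyl ring A unit, C3 and C5 are mirror-related, so monochlorination has a single outcome.
- The last disconnection removes three benzyl groups (O2, O2', CO2H). Before that, both aryl–propyl bonds (C6–CH2 and C6'–CH2) are cut together, giving a bis-triflate depside and propylzinc bromide.
- The depside C(=O)–O4' bond comes from the ring A acid chloride and the only unchelated phenol of benzyl 2,4,6-trihydroxybenzoate. Ring B, still symmetric, is then monotriflated and benzylated on the depside.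
- Ring A is built from 2,4,6-trihydroxybenzaldehyde (O4 methylation, chlorination, O6 triflation, O2 benzylation) and oxidised to the acid only afterwards. An ester between two ortho substituents could not be hydrolysed beside an aryl triflate.
- No ring is formed: both benzene rings are bought as phloroglucinol derivatives.

Key step: step 10

Remark: in ring A, C1 bears the depside carbonyl (C2 O, C3 Cl, C4 OMe, C6 propyl or OTf). In ring B, C1' bears the carboxyl carbon (C2' O, C4' depside O, C6' propyl or OTf). Triflyloxy = OSO2CF3. The target has no stereocentre, so no configuration has to be set.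

Step 1
Reactants: 1 2,4,6-trihydroxybenzaldehyde
Product: 2 2,6-dihydroxy-4-methoxybenzaldehyde
Conditions: MeOH (1.05 equiv), PPh3, DIAD, THF, 0 °C → rt
Reagents that add atoms: methanol, CO
Why: Mitsunobu etherification takes the most acidic and only unchelated phenol, the C4 hydroxyl para to the formyl group, while the C2 and C6 hydroxyls are tied to the carbonyl oxygen by hydrogen bonding and should stay free with one equivalent of reagent.

Step 2
Reactants: 2 2,6-dihydroxy-4-methoxybenzaldehyde
Product: 3 3-chloro-2,6-dihydroxy-4-methoxybenzaldehyde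
Conditions: SO2Cl2 (1.0 equiv), Et2O, 0 °C
Reagents that add atoms: sulfuryl chloride, O=S(=O)(Cl)Cl
Why: Electrophilic aromatic chlorination of a compound with a mirror plane through C1 and C4, in which C3 and C5 are the same position (ortho to OH and OMe, para to the other OH), so only one monochloride can form and the first chlorine slows a second attack.

Step 3
Reactants: 3 3-chloro-2,6-dihydroxy-4-methoxybenzaldehyde
Product: 4 3-chloro-2-hydroxy-4-methoxy-6-(triflyloxy)benzaldehyde
Conditions: Tf2O (1.05 equiv), pyridine, CH2Cl2, −78 → −20 °C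
Reagents that add atoms: trifluoromethanesulfonic anhydride, O=S(=O)(OS(=O)(=O)C(F)(F)F)C(F)(F)F
Why: Kinetic phenol O-triflation with a weak base should take the C6 oxygen, because the C6 hydroxyl has only H5 as outer neighbour, whereas the C2 hydroxyl is wedged between Cl3 and the formyl group and, as the more acidic donor pressed towards the carbonyl oxygen, holds the stronger hydrogen bond.

Step 4
Reactants: 4 3-chloro-2-hydroxy-4-methoxy-6-(triflyloxy)benzaldehyde
Product: 5 2-(benzyloxy)-3-chloro-4-methoxy-6-(triflyloxy)benzaldehyde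
Conditions: BnOH, PPh3, DIAD, THF, 0 °C → rt
Reagents that add atoms: benzyl alcohol, OCc1ccccc1
Why: Mitsunobu etherification with a primary benzylic alcohol works on doubly flanked but acidic phenols, and because no free phenoxide persists in solution the activated aryl triflate is not exposed to the intermolecular triflyl transfer that carbonate bases could cause.

Step 5
Reactants: 5 2-(benzyloxy)-3-chloro-4-methoxy-6-(triflyloxy)benzaldehyde
Product: 6 2-(benzyloxy)-3-chloro-4-methoxy-6-(triflyloxy)benzoic acid
Conditions: NaClO2, NaH2PO4, 2-methyl-2-butene, t-BuOH/THF/H2O, rt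
Reagents that add atoms: sodium chlorite, [Na+].[O-]Cl=O
Why: Pinnick oxidation converts even doubly ortho-substituted benzaldehydes into acids at about pH 4, where triflate, benzyl ether and aryl chloride are inert, and 2-methyl-2-butene traps the hypochlorous acid before it can chlorinate C5.

Step 6
Reactants: 7 2,4,6-trihydroxybenzoic acid
Product: 8 benzyl 2,4,6-trihydroxybenzoate
Conditions: BnBr (1.05 equiv), KHCO3, DMF, rt
Reagents that add atoms: benzyl bromide, BrCc1ccccc1
Why: Carboxylate O-alkylation (SN2), in which KHCO3 deprotonates only the strongly acidic carboxyl group, the phenols stay protonated, and room temperature avoids the easy decarboxylation of this acid.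

Step 7
Reactants: 6 2-(benzyloxy)-3-chloro-4-methoxy-6-(triflyloxy)benzoic acid; 8 benzyl 2,4,6-trihydroxybenzoate
Product: 10 benzyl 4-{[2-(benzyloxy)-3-chloro-4-methoxy-6-(triflyloxy)benzoyl]oxy}-2,6-dihydroxybenzoate, via acid chloride 9 (not isolated)
Conditions: (COCl)2, cat. DMF, CH2Cl2, 0 °C → rt, evaporate; then 8 (1.1 equiv), Et3N (1.1 equiv), cat. DMAP, CH2Cl2/THF, 0 °C → rt
Reagents that add atoms: oxalyl chloride, O=C(Cl)C(=O)Cl (its chlorine stands in 9 only)
Why: Acid chloride formation followed by DMAP-catalysed phenol acylation (depside esterification), in which the small and reactive acyl chloride overcomes the two ortho substituents of ring A, and of the three phenols of 8 only the C4' hydroxyl is unchelated and most acidic, so it should be acylated selectively and faster than any attack on the triflate.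

Step 8
Reactants: 10 benzyl 4-{[2-(benzyloxy)-3-chloro-4-methoxy-6-(triflyloxy)benzoyl]oxy}-2,6-dihydroxybenzoate
Product: 11 benzyl 4-{[2-(benzyloxy)-3-chloro-4-methoxy-6-(triflyloxy)benzoyl]oxy}-2-hydroxy-6-(triflyloxy)benzoate
Conditions: Tf2O (1.0 equiv), pyridine, CH2Cl2, −40 → 0 °C
Reagents that add atoms: trifluoromethanesulfonic anhydride, O=S(=O)(OS(=O)(=O)C(F)(F)F)C(F)(F)F
Why: Phenol O-triflation of a locally symmetric diol, where the C2' and C6' hydroxyls are equivalent so only one monotriflate exists, and after the first sulfonylation the remaining hydroxyl sits on a poorer ring as the sole hydrogen-bond partner of the ester carbonyl, which holds back a second triflation.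

Step 9
Reactants: 11 benzyl 4-{[2-(benzyloxy)-3-chloro-4-methoxy-6-(triflyloxy)benzoyl]oxy}-2-hydroxy-6-(triflyloxy)benzoate
Product: 12 benzyl 2-(benzyloxy)-4-{[2-(benzyloxy)-3-chloro-4-methoxy-6-(triflyloxy)benzoyl]oxy}-6-(triflyloxy)benzoate
Conditions: BnOH, PPh3, DIAD, THF, 0 °C → rt
Reagents that add atoms: benzyl alcohol, OCc1ccccc1
Why: Mitsunobu etherification of the acidic salicylate-type phenol under neutral conditions spares both triflates and the depside ester, whose carbonyl is shielded against benzyl alcohol by its two ortho substituents.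

Step 10
Reactants: 12 benzyl 2-(benzyloxy)-4-{[2-(benzyloxy)-3-chloro-4-methoxy-6-(triflyloxy)benzoyl]oxy}-6-(triflyloxy)benzoate; 13 propylzinc bromide
Product: 16 benzyl 2-(benzyloxy)-4-{[2-(benzyloxy)-3-chloro-4-methoxy-6-propylbenzoyl]oxy}-6-propylbenzoate (tribenzyl-protected 3-chlorodivaricatic acid), via ring A monopropyl monotriflate 14 (not isolated), via ring B monopropyl monotriflate 15 (not isolated)
Conditions: n-PrZnBr (0.5 M in THF, 3.5 equiv), PdCl2(dppf) (10 mol %), THF, 50 °C
Reagents that add atoms: propylzinc bromide 13, CCC[Zn]Br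
Why: PdCl2(dppf) is reduced by the organozinc to zerovalent palladium, which inserts into each C–OTf bond (eased by the ortho carbonyl group), propyl passes from zinc to palladium, and reductive elimination from the divalent aryl(propyl)palladium complex forms C6–CH2 in ring A and C6'–CH2 in ring B by way of 14 and 15. The closest known reaction type is the Negishi (or B-alkyl Suzuki) alkylation of 2-(triflyloxy)benzoates made from polyhydroxybenzoic acids, here run at two sites in one flask. No ring is closed and no stereocentre is made. Selectivity for C–OTf over C3–Cl is needed and is secured because the chloride sits on an electron-rich carbon between OBn and OMe and a dppf-ligated catalyst at 50 °C does not insert into such aryl chlorides, which is why more active bulky monophosphine or carbene catalysts are avoided. Beta-hydride elimination, which would reduce a C–OTf bond to C–H, is held back by the wide bite angle of dppf, which speeds reductive elimination, and a primary alkyl group has little tendency to isomerise. The alkylzinc halide is neither basic nor nucleophilic enough to attack the shielded depside ester or the benzyl ester, and each triflate has only one ortho substituent, so an excess of 13 should drive both sites to completion.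

Step 11
Reactants: 16 benzyl 2-(benzyloxy)-4-{[2-(benzyloxy)-3-chloro-4-methoxy-6-propylbenzoyl]oxy}-6-propylbenzoate
Product: 17 3-chlorodivaricatic acid
Conditions: H2 (1 atm), Pd/C (10 wt % palladium on carbon), EtOAc, rt, stopped at full debenzylation
Reagents that add atoms: none
Why: Catalytic hydrogenolysis of the three benzylic C–O bonds frees both phenols and the acid, and in neutral ethyl acetate without base at one atmosphere the electron-rich aryl chloride flanked by two oxygen substituents should be reduced far more slowly than the benzyl groups.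

**Compound list**
1 | 2,4,6-trihydroxybenzaldehyde | O=Cc1c(O)cc(O)cc1O | starting material
2 | 2,6-dihydroxy-4-methoxybenzaldehyde | COc1cc(O)c(C=O)c(O)c1 | intermediate
3 | 3-chloro-2,6-dihydroxy-4-methoxybenzaldehyde | COc1cc(O)c(C=O)c(O)c1Cl | intermediate
4 | 3-chloro-2-hydroxy-4-methoxy-6-(triflyloxy)benzaldehyde | COc1cc(OS(=O)(=O)C(F)(F)F)c(C=O)c(O)c1Cl | intermediate
5 | 2-(benzyloxy)-3-chloro-4-methoxy-6-(triflyloxy)benzaldehyde | COc1cc(OS(=O)(=O)C(F)(F)F)c(C=O)c(OCc2ccccc2)c1Cl | intermediate
6 | 2-(benzyloxy)-3-chloro-4-methoxy-6-(triflyloxy)benzoic acid | COc1cc(OS(=O)(=O)C(F)(F)F)c(C(=O)O)c(OCc2ccccc2)c1Cl | intermediate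
7 | 2,4,6-trihydroxybenzoic acid | O=C(O)c1c(O)cc(O)cc1O | starting material
8 | benzyl 2,4,6-trihydroxybenzoate | O=C(OCc1ccccc1)c1c(O)cc(O)cc1O | intermediate
9 | 2-(benzyloxy)-3-chloro-4-methoxy-6-(triflyloxy)benzoyl chloride (not isolated) | COc1cc(OS(=O)(=O)C(F)(F)F)c(C(=O)Cl)c(OCc2ccccc2)c1Cl | intermediate
10 | benzyl 4-{[2-(benzyloxy)-3-chloro-4-methoxy-6-(triflyloxy)benzoyl]oxy}-2,6-dihydroxybenzoate | O=C(OCc1ccccc1)c1c(O)cc(OC(=O)c2c(OS(=O)(=O)C(F)(F)F)cc(OC)c(Cl)c2OCc2ccccc2)cc1O | intermediate
11 | benzyl 4-{[2-(benzyloxy)-3-chloro-4-methoxy-6-(triflyloxy)benzoyl]oxy}-2-hydroxy-6-(triflyloxy)benzoate | O=C(OCc1ccccc1)c1c(O)cc(OC(=O)c2c(OS(=O)(=O)C(F)(F)F)cc(OC)c(Cl)c2OCc2ccccc2)cc1OS(=O)(=O)C(F)(F)F | intermediate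
12 | benzyl 2-(benzyloxy)-4-{[2-(benzyloxy)-3-chloro-4-methoxy-6-(triflyloxy)benzoyl]oxy}-6-(triflyloxy)benzoate | O=C(OCc1ccccc1)c1c(OCc2ccccc2)cc(OC(=O)c2c(OS(=O)(=O)C(F)(F)F)cc(OC)c(Cl)c2OCc2ccccc2)cc1OS(=O)(=O)C(F)(F)F | intermediate
13 | propylzinc bromide | CCC[Zn]Br | starting material
14 | benzyl 2-(benzyloxy)-4-{[2-(benzyloxy)-3-chloro-4-methoxy-6-propylbenzoyl]oxy}-6-(triflyloxy)benzoate (not isolated) | O=C(OCc1ccccc1)c1c(OCc2ccccc2)cc(OC(=O)c2c(CCC)cc(OC)c(Cl)c2OCc2ccccc2)cc1OS(=O)(=O)C(F)(F)F | intermediate
15 | benzyl 2-(benzyloxy)-4-{[2-(benzyloxy)-3-chloro-4-methoxy-6-(triflyloxy)benzoyl]oxy}-6-propylbenzoate (not isolated) | CCCc1cc(OC(=O)c2c(OS(=O)(=O)C(F)(F)F)cc(OC)c(Cl)c2OCc2ccccc2)cc(OCc2ccccc2)c1C(=O)OCc1ccccc1 | intermediate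
16 | benzyl 2-(benzyloxy)-4-{[2-(benzyloxy)-3-chloro-4-methoxy-6-propylbenzoyl]oxy}-6-propylbenzoate | CCCc1cc(OC(=O)c2c(CCC)cc(OC)c(Cl)c2OCc2ccccc2)cc(OCc2ccccc2)c1C(=O)OCc1ccccc1 | intermediate
17 | 3-chlorodivaricatic acid | CCCc1cc(OC(=O)c2c(CCC)cc(OC)c(Cl)c2O)cc(O)c1C(=O)O | target

**Step count**
Total step count: 11.
Longest linear sequence: 10 steps (steps 1–5 and 7–11, from 1 to 17). Step 6 is a one-step side branch.

**Steps most likely to fail**

1. Step 10.
   - Risk: the reaction may stall after the first coupling. Beta-hydride elimination may also outrun reductive elimination and reduce a C–OTf bond to C–H.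
   - Fallback: starting from 12, a twofold Stille allylation (allyltributylstannane, Pd(PPh3)4, LiCl, 1,4-dioxane, 90 °C) is used. This is a neutral coupling whose allyl ligand offers no beta-hydride pathway. It should give benzyl 2-allyl-4-{[6-allyl-2-(benzyloxy)-3-chloro-4-methoxybenzoyl]oxy}-6-(benzyloxy)benzoate F1.
   - Return: hydrogenation over Pd/C in EtOAc then saturates both alkenes while it removes the three benzyl groups, so the fallback comes back to the route at 17.

2. Step 3.
   - Risk: site selection between the C2 and C6 hydroxyls may be poor, or both may be sulfonylated.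
   - Fallback: a protecting-group relay from 3. TBDPSCl and imidazole in CH2Cl2/DMF use an electrophile far larger than triflyl, and phenol silylation can equilibrate towards the less crowded oxygen. This should give 6-[(tert-butyldiphenylsilyl)oxy]-3-chloro-2-hydroxy-4-methoxybenzaldehyde F2.
   - Mitsunobu benzylation (BnOH, PPh3, DIAD) gives 2-(benzyloxy)-6-[(tert-butyldiphenylsilyl)oxy]-3-chloro-4-methoxybenzaldehyde F3.
   - Buffered fluoride (TBAF, AcOH, THF, 0 °C) is harmless here because no triflate is yet present, and it frees 2-(benzyloxy)-3-chloro-6-hydroxy-4-methoxybenzaldehyde F4.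
   - Return: triflation of the only remaining hydroxyl (Tf2O, pyridine) comes back to the route at 5.

3. Step 11.
   - Risk: hydrodechlorination at C3 may compete while the hindered C2 benzyl ether is cleaved slowly.
   - Fallback: starting from 16, a Lewis-acid debenzylation (BCl3, pentamethylbenzene as cation scavenger, CH2Cl2, −78 → −20 °C) involves neither hydrogen nor a metal surface, so the C–Cl bond cannot be reduced.
   - The ortho carbonyl groups assist cleavage of both benzyl ethers and then of the benzyl ester by chelation, while the unchelated C4 methyl ether should stay.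
   - Return: the fallback comes back to the route at 17 and makes no new compound (F0).

**Further compounds**
F1 | step 10 | benzyl 2-allyl-4-{[6-allyl-2-(benzyloxy)-3-chloro-4-methoxybenzoyl]oxy}-6-(benzyloxy)benzoate | C=CCc1cc(OC(=O)c2c(CC=C)cc(OC)c(Cl)c2OCc2ccccc2)cc(OCc2ccccc2)c1C(=O)OCc1ccccc1
F2 | step 3 | 6-[(tert-butyldiphenylsilyl)oxy]-3-chloro-2-hydroxy-4-methoxybenzaldehyde | COc1cc(O[Si](c2ccccc2)(c2ccccc2)C(C)(C)C)c(C=O)c(O)c1Cl
F3 | step 3 | 2-(benzyloxy)-6-[(tert-butyldiphenylsilyl)oxy]-3-chloro-4-methoxybenzaldehyde | COc1cc(O[Si](c2ccccc2)(c2ccccc2)C(C)(C)C)c(C=O)c(OCc2ccccc2)c1Cl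
F4 | step 3 | 2-(benzyloxy)-3-chloro-6-hydroxy-4-methoxybenzaldehyde | COc1cc(O)c(C=O)c(OCc2ccccc2)c1Cl
F0 | step 11 | none | none
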